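The target consists of two identical halves joined at its ether oxygen, so both aryl–CH2 bonds are forged in one flask from one aryl bromide and a CH2–O–CH2 linchpin. The decisive event is the second of two Stille couplings. It joins ring carbon C1 of 1,2,3-tribromo-4,5-bis(silyloxy)benzene to the OCH2 carbon of the benzyl stannylmethyl ether generated by the first coupling. The step exploits the contiguous C1–C2–C3 tribromide. Only C1 has an ortho hydrogen (C6–H), whereas C2 and C3 are flanked on both sides, so palladium inserts at C1 and the C2/C3 bromines of each benzene ring survive. The precursors are silylated 3,4,5-tribromocatechol and bis(tributylstannylmethyl) ether.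

Key step: step 4

Remark: the target has no stereocentre and is achiral, so no step has to control configuration. Ring numbering used throughout: C1 = carbon that carries (or will carry) the CH2, C2/C3 = C–Br, C4/C5 = C–O, C6 = C–H.

Step 1
Reactants: 1 4,5-dibromocatechol (4,5-dibromobenzene-1,2-diol)
Product: 2 3,4,5-tribromocatechol (3,4,5-tribromobenzene-1,2-diol)
Conditions: Br2 (1.0 equiv), AcOH, rt
Reagents that add atoms: bromine, BrBr
Why: Electrophilic aromatic bromination: the two remaining ring C–H positions of 1 are equivalent by symmetry and each lies ortho to a hydroxyl group, so only one tribromide can form, and the third bromine deactivates the ring enough for one equivalent of bromine to stop there.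

Step 2
Reactants: 2 3,4,5-tribromocatechol
Product: 3 1,2,3-tribromo-4,5-bis(tert-butyldimethylsilyloxy)benzene
Conditions: TBSCl (2.4 equiv), imidazole (5 equiv), DMF, rt
Reagents that add atoms: tert-butyldimethylsilyl chloride, CC(C)(C)[Si](C)(C)Cl
Why: Imidazole-promoted O-silylation of the two acidic phenols masks them as fluoride-labile, non-coordinating, bulky ethers that also shield the neighbouring C3–Br bond in step 4.

Step 3
Reactants: 4 (tributylstannyl)methanol; 5 tributyl(iodomethyl)stannane
Product: 7 bis[(tributylstannyl)methyl] ether, via sodium (tributylstannyl)methoxide 6 (not isolated)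
Conditions: NaH (1.1 equiv), THF/DMF, 0 °C; then 5, 0 °C to rt
Reagents that add atoms: none
Why: Williamson ether synthesis: the primary alkoxide 6 displaces iodide from the unhindered iodomethylstannane 5, which is the O-alkylation by which alkoxymethylstannanes are routinely made, and NaH touches neither C–Sn bond.

Step 4
Reactants: 3 1,2,3-tribromo-4,5-bis(tert-butyldimethylsilyloxy)benzene (2.3 equiv); 7 bis[(tributylstannyl)methyl] ether (1.0 equiv)
Product: 9 bis[2,3-dibromo-4,5-bis(tert-butyldimethylsilyloxy)benzyl] ether, via tributyl({[2,3-dibromo-4,5-bis(tert-butyldimethylsilyloxy)benzyl]oxy}methyl)stannane 8 (not isolated)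
Conditions: Pd(PPh3)4 (5 mol %), CuI (10 mol %), dry 1,4-dioxane, 95 °C, Ar; 7 added by syringe pump to 3
Reagents that add atoms: none
Why: This is a Migita–Kosugi–Stille coupling of an α-alkoxymethylstannane with an aryl bromide (the known Pd-catalysed alkoxymethylation of aryl bromides with Bu3SnCH2OR), run twice in one flask: Pd(0) inserts into the C1–Br bond of 3, the CH2–Sn carbon of 7 transmetallates in preference to butyl because of its α-oxygen, and reductive elimination gives 8, whose remaining CH2–SnBu3 group then transmetallates to a second ArPdBr so that reductive elimination forms the aryl C1–CH2 bond that unites the two halves in 9. No ring is closed and no stereocentre is created. The selectivity needed is insertion at one of three C–Br bonds: C1–Br has an ortho hydrogen (C6–H), C2–Br lies between two bromines and C3–Br between a bromine and a bulky OTBS group, and PPh3-ligated Pd(0) couples 1,2,3-trihaloarenes at the less hindered terminal halogen. After coupling, both remaining bromines of each ring are di-ortho-substituted, so 8 and 9 should be less reactive than 3 and over-coupling is disfavoured. The one competing path, insertion into the C2–Br bond of 8 followed by closure onto its own stannylmethyl arm, is suppressed by keeping 3 in excess through slow addition of 7. The conditions are neutral and fluoride-free, so the aryl silyl ethers should persist.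

Step 5
Reactants: 9 bis[2,3-dibromo-4,5-bis(tert-butyldimethylsilyloxy)benzyl] ether
Product: 10 bis(2,3-dibromo-4,5-dihydroxybenzyl) ether (target)
Conditions: TBAF (4.4 equiv), AcOH (5 equiv), THF, 0 °C, Ar; pH 4–5 buffer work-up
Reagents that add atoms: none
Why: Fluoride-induced cleavage of the four aryl silyl ethers is driven by Si–F bond formation, and the acetic acid buffer protonates each phenoxide at once, so the dibenzyl ether and the aryl bromides should stay untouched.

Compound list
1 | 4,5-dibromocatechol (4,5-dibromobenzene-1,2-diol) | Oc1cc(Br)c(Br)cc1O | starting material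
2 | 3,4,5-tribromocatechol (3,4,5-tribromobenzene-1,2-diol) | Oc1cc(Br)c(Br)c(Br)c1O | intermediate
3 | 1,2,3-tribromo-4,5-bis(tert-butyldimethylsilyloxy)benzene | CC(C)(C)[Si](C)(C)Oc1cc(Br)c(Br)c(Br)c1O[Si](C)(C)C(C)(C)C | intermediate
4 | (tributylstannyl)methanol | CCCC[Sn](CCCC)(CCCC)CO | starting material
5 | tributyl(iodomethyl)stannane | CCCC[Sn](CCCC)(CCCC)CI | starting material
6 | sodium (tributylstannyl)methoxide | CCCC[Sn](CCCC)(CCCC)C[O-].[Na+] | intermediate
7 | bis[(tributylstannyl)methyl] ether | CCCC[Sn](CCCC)(CCCC)COC[Sn](CCCC)(CCCC)CCCC | intermediate
8 | tributyl({[2,3-dibromo-4,5-bis(tert-butyldimethylsilyloxy)benzyl]oxy}methyl)stannane | CCCC[Sn](CCCC)(CCCC)COCc1cc(O[Si](C)(C)C(C)(C)C)c(O[Si](C)(C)C(C)(C)C)c(Br)c1Br | intermediate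
9 | bis[2,3-dibromo-4,5-bis(tert-butyldimethylsilyloxy)benzyl] ether | CC(C)(C)[Si](C)(C)Oc1cc(COCc2cc(O[Si](C)(C)C(C)(C)C)c(O[Si](C)(C)C(C)(C)C)c(Br)c2Br)c(Br)c(Br)c1O[Si](C)(C)C(C)(C)C | intermediate
10 | bis(2,3-dibromo-4,5-dihydroxybenzyl) ether | Oc1cc(COCc2cc(O)c(O)c(Br)c2Br)c(Br)c(Br)c1O | target

Total step count: 5. Longest linear sequence: 4 steps (1 → 2 → 3 → 9 → 10); step 3 is a one-step side branch.

Steps most likely to fail

1. Step 4 (key step).
- **Risk:** transfer of the sp3 carbon from tin to palladium is slow. Palladium may therefore begin to insert into the hindered C–Br bonds, with loss of site selectivity and oligomerisation. The mono-coupled stannane may also close onto its own neighbouring C–Br bond instead of meeting a second aryl bromide.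
- **Fallback:** radical capture at nickel replaces two-electron transmetallation from tin. It sets out from 3. Compound 3 and the pre-dried dicaesium salt of commercial diglycolic acid (OC(=O)COCC(=O)O) are irradiated with blue light in DMA at rt. The catalysts are Ir[dF(CF3)ppy]2(dtbbpy)PF6 and NiCl2·glyme/dtbbpy, as in the known metallaphotoredox decarboxylative arylation of α-alkoxy acids.
- The first decarboxylation–arylation should give {[2,3-dibromo-4,5-bis(tert-butyldimethylsilyloxy)benzyl]oxy}acetic acid F1 (as its caesium salt). Loss of CO2 from it gives a benzyloxymethyl radical, which the arylnickel species from a second molecule of 3 captures. The sequence comes back to the route at 9.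
- The radical can reach its own ring only by a 5-endo attack, so the intramolecular leak of the tin route is closed.

2. Step 5.
- **Risk:** the C4 phenoxide released by fluoride lies para to the benzylic ether carbon. It may expel the other half as an alkoxide through a p-quinone methide, which would cut or scramble the ether. The catecholates may also be oxidised by air.
- **Fallback:** acid-labile acetal protection, so that the unmasking runs at low pH. No phenoxide forms there, and the ortho and meta bromines retard ionisation of the benzylic C–O bond. It sets out from 2.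
- MOMCl and iPr2NEt in CH2Cl2 give 1,2,3-tribromo-4,5-bis(methoxymethoxy)benzene F2.
- The double Stille coupling with 7 under the conditions of step 4 passes through tributyl({[2,3-dibromo-4,5-bis(methoxymethoxy)benzyl]oxy}methyl)stannane F3 and gives bis[2,3-dibromo-4,5-bis(methoxymethoxy)benzyl] ether F4.
- Catalytic HCl in THF/H2O at 40 °C hydrolyses the four acetals, and the sequence comes back to the route at 10.

3. Step 1.
- **Risk:** over-bromination at the last ring C–H and oxidation of the catechol to the o-quinone by bromine. Either would give mixtures that are hard to separate.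
- **Fallback:** the third bromine is delivered by deprotonative metalation instead of electrophilic substitution, so exactly one halogen enters per metalation. It sets out from 1.
- Silylation (TBSCl, imidazole, DMF) gives 1,2-dibromo-4,5-bis(tert-butyldimethylsilyloxy)benzene F5.
- TMPLi is added to F5 and ZnCl2·2LiCl in THF at −78 °C (in situ trapping metalation). This removes one of the two equivalent protons that lie between bromine and oxygen and gives [2,3-dibromo-5,6-bis(tert-butyldimethylsilyloxy)phenyl]zinc chloride F6. The immediate zinc trap forestalls halogen dance and silyl migration.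
- Br2 at −78 to 0 °C brominates the C–Zn bond, and the sequence comes back to the route at 3, by-passing 2.

Further compounds
F1 | step 4 | {[2,3-dibromo-4,5-bis(tert-butyldimethylsilyloxy)benzyl]oxy}acetic acid | OC(=O)COCc1cc(O[Si](C)(C)C(C)(C)C)c(O[Si](C)(C)C(C)(C)C)c(Br)c1Br
F2 | step 5 | 1,2,3-tribromo-4,5-bis(methoxymethoxy)benzene | COCOc1cc(Br)c(Br)c(Br)c1OCOC
F3 | step 5 | tributyl({[2,3-dibromo-4,5-bis(methoxymethoxy)benzyl]oxy}methyl)stannane | CCCC[Sn](CCCC)(CCCC)COCc1cc(OCOC)c(OCOC)c(Br)c1Br
F4 | step 5 | bis[2,3-dibromo-4,5-bis(methoxymethoxy)benzyl] ether | COCOc1cc(COCc2cc(OCOC)c(OCOC)c(Br)c2Br)c(Br)c(Br)c1OCOC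
F5 | step 1 | 1,2-dibromo-4,5-bis(tert-butyldimethylsilyloxy)benzene | CC(C)(C)[Si](C)(C)Oc1cc(Br)c(Br)cc1O[Si](C)(C)C(C)(C)C
F6 | step 1 | [2,3-dibromo-5,6-bis(tert-butyldimethylsilyloxy)phenyl]zinc chloride | Cl[Zn]c1c(Br)c(Br)cc(O[Si](C)(C)C(C)(C)C)c1O[Si](C)(C)C(C)(C)C
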